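**Retrosynthetic overview**
- The C2 stereocentre is set last, by face-selective addition of H2 to the C2=C3 enol ether of the 2-aryl-4H-chromene.
- Ring C, the only ring built, comes from cyclodehydration (O1–C2 bond) of the 3-(2-hydroxyaryl)propyl aryl ketone. Rings A and B are bought.
- Key disconnection C4–C4a: the β-carbon of the aryl ketone acts as a homoenolate (d3 synthon) and is joined to the C–Br carbon of ring A. Both carbons are normally electrophilic.
- The homoenolate is stored as a 1-arylcyclopropanol (Kulinkovich reaction on the ring B ester). The ring A partner is the unprotected ortho-bromophenol.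
- Ring order: temporary cyclopropane, then ring opening, then ring C.

Assumption: a sequence telescoped without isolating the intermediate counts as one step, and the sense of induction in step 4 is confirmed on pilot scale (chiral HPLC, sign of rotation) before scale-up.

**Step 1**
Reactants: 1 methyl 3,4,5-trimethoxybenzoate
Product: 2 1-(3,4,5-trimethoxyphenyl)cyclopropan-1-ol
Conditions: EtMgBr (2.6 equiv, slow addition), Ti(OiPr)4 (20 mol %), THF/Et2O, 0 °C to rt; aq. NH4Cl
Reagents that add atoms: ethylmagnesium bromide, CC[Mg]Br
Why: Kulinkovich cyclopropanation, in which EtMgBr and Ti(OiPr)4 form a titanacyclopropane that acts as a 1,2-dicarbanion and adds twice to the ester carbonyl with loss of methoxide, while the aryl methyl ethers are inert and no stereocentre is formed.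

**Step 2**
Reactants: 3 2,3-dimethoxyphenol
Product: 4 6-bromo-2,3-dimethoxyphenol
Conditions: NBS (1.0 equiv), i-Pr2NH (10 mol %), CH2Cl2, 0 °C to rt
Reagents that add atoms: N-bromosuccinimide, O=C1CCC(=O)N1Br
Why: Amine-catalysed ortho-selective electrophilic aromatic bromination, in which the N-bromoamine made in the flask is hydrogen-bonded to the phenol OH and delivers bromine to C6, the only free ortho position and also para to the 3-OMe group, so both directing effects agree and a second ortho bromination is impossible; no stereocentre is formed.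

**Step 3 (key step)**
Reactants: 2 1-(3,4,5-trimethoxyphenyl)cyclopropan-1-ol (1.3 equiv); 4 6-bromo-2,3-dimethoxyphenol
Product: 8 7,8-dimethoxy-2-(3,4,5-trimethoxyphenyl)-4H-chromene, via arylpalladium homoenolate 5 (not isolated), via hydroxy ketone 6 (not isolated), via cyclic hemiketal 7 (not isolated)
Conditions: Pd(OAc)2 (5 mol %), XPhos (10 mol %), Cs2CO3 (2.5 equiv), toluene, 80 °C; aq. NH4Cl wash, then crude in toluene, p-TsOH·H2O (3 mol %), Dean–Stark, reflux, Ar
Reagents that add atoms: none
Why: Proposed new method: zerovalent palladium inserts into the C–Br bond of 4, the caesium alkoxide of 2 binds to the resulting arylpalladium bromide, and strain-driven β-carbon elimination opens the ring to homoenolate 5, whose β-carbon is joined to the aryl carbon by reductive elimination (favoured over β-hydride elimination by the bulky XPhos) to give 6, which under acid closes to 7 and loses water to the conjugated enol ether 8; the closest known reaction type is the palladium-catalysed cross-coupling of cyclopropanol-derived ketone homoenolates with aryl bromides, which also works with unprotected ortho-bromoanilines that condense in the flask to quinolines, and the new elements are the free ortho-bromophenol and the telescoped cyclodehydration; no stereocentre is formed.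

**Step 4**
Reactants: 8 7,8-dimethoxy-2-(3,4,5-trimethoxyphenyl)-4H-chromene
Product: 9 (2S)-7,8-dimethoxy-2-(3,4,5-trimethoxyphenyl)chromane, which is (2S)-7,8,3',4',5'-pentamethoxyflavan
Conditions: [Ir(cod)(L)][B(C6H3-3,5-(CF3)2)4] (1 mol %), H2 (50 bar), CH2Cl2, rt. L is the D-threonine-derived (4R,5R)-ThrePHOX, the dicyclohexylphosphinite of 1,3-diphenyl-2-[(4R,5R)-5-methyl-2-phenyl-4,5-dihydrooxazol-4-yl]propan-2-ol
Reagents that add atoms: none
Why: Iridium–N,P-catalysed asymmetric hydrogenation of a trisubstituted cyclic enol ether, a reaction type for which 2-aryl-4H-chromenes are established substrates giving 2-arylchromanes in high ee: in the quadrant model the olefin binds with its only vinylic hydrogen (H-3) in the hindered quadrant, 8 has the same layout as (E)-1,2-diphenylpropene (aryl cis to the vinylic H), so the ligand series that gives (S)-1,2-diphenylpropane adds H2 to the Re face of C2 and sets (2S), while the methyl ethers and the benzylic C–O bond are inert and no later step can scramble C2.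

**Compound list**
1 | methyl 3,4,5-trimethoxybenzoate | COC(=O)c1cc(OC)c(OC)c(OC)c1 | starting material
2 | 1-(3,4,5-trimethoxyphenyl)cyclopropan-1-ol | COc1cc(C2(O)CC2)cc(OC)c1OC | intermediate
3 | 2,3-dimethoxyphenol | COc1cccc(O)c1OC | starting material
4 | 6-bromo-2,3-dimethoxyphenol | COc1ccc(Br)c(O)c1OC | intermediate
5 | (2-hydroxy-3,4-dimethoxyphenyl)[3-oxo-3-(3,4,5-trimethoxyphenyl)propyl]palladium, XPhos ligand not drawn | COc1cc(C(=O)CC[Pd]c2ccc(OC)c(OC)c2O)cc(OC)c1OC | intermediate
6 | 3-(2-hydroxy-3,4-dimethoxyphenyl)-1-(3,4,5-trimethoxyphenyl)propan-1-one | COc1cc(C(=O)CCc2ccc(OC)c(OC)c2O)cc(OC)c1OC | intermediate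
7 | 7,8-dimethoxy-2-(3,4,5-trimethoxyphenyl)chroman-2-ol (racemic hemiketal) | COc1cc(C2(O)CCc3ccc(OC)c(OC)c3O2)cc(OC)c1OC | intermediate
8 | 7,8-dimethoxy-2-(3,4,5-trimethoxyphenyl)-4H-chromene | COc1cc(C2=CCc3ccc(OC)c(OC)c3O2)cc(OC)c1OC | intermediate
9 | (2S)-7,8,3',4',5'-pentamethoxyflavan | COc1cc([C@@H]2CCc3ccc(OC)c(OC)c3O2)cc(OC)c1OC | target

**Total step count:** 4. **Longest linear sequence:** 3 (steps 1, 3, 4).

**Three steps most likely to fail**

Step 3. The phenoxide of 4 may slow oxidative addition or block palladium. β-Hydride elimination from 5 may give the enone, base may isomerise 2 to the ethyl ketone, and acid may disproportionate part of 8. The fallback sets out from 2 and 4 and comes back at 6. It turns the β-hydride elimination into the planned path. Compound 2 is opened oxidatively (Pd(OAc)2 cat., pyridine, O2, toluene, 80 °C) to 1-(3,4,5-trimethoxyphenyl)prop-2-en-1-one F1. A Heck reaction of this enone with 4 (Pd(OAc)2, P(o-Tol)3, NaOAc, DMF, 100 °C) gives (E)-3-(2-hydroxy-3,4-dimethoxyphenyl)-1-(3,4,5-trimethoxyphenyl)prop-2-en-1-one F2. Hydrogenation of its C=C bond (H2, Pd/C, EtOAc, rt) leads to 6, which enters the acid stage of step 3.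

Step 4. The ee or the sense of induction may not match the model, the acidic iridium hydrides may protonate the enol ether and open a racemic pathway, and 8 can oxidise in air to the flavylium salt. The fallback sets out from 6, isolated by stopping step 3 after the wash, and comes back at 9. Transfer hydrogenation with RuCl[(R,R)-TsDPEN](p-cymene) in HCO2H/Et3N 5:2 at rt gives (1R)-3-(2-hydroxy-3,4-dimethoxyphenyl)-1-(3,4,5-trimethoxyphenyl)propan-1-ol F3. The (R,R) catalyst gives (R)-carbinols from aryl alkyl ketones. An intramolecular Mitsunobu etherification (PPh3, DIAD, THF, 0 °C) then closes ring C by SN2 displacement with inversion, giving (2S)-9.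

Step 2. Bromination para to the OH (at C4), overbromination or oxidation of the electron-rich phenol could compete. The fallback sets out from 3 and comes back at 4, and it fixes the position by directed metalation. Compound 3 is converted (MOMCl, i-Pr2NEt, CH2Cl2) into 1,2-dimethoxy-3-(methoxymethoxy)benzene F4. Lithiation next to the stronger OMOM director (n-BuLi, TMEDA, THF, 0 °C) and quenching with BrCF2CF2Br gives 1-bromo-3,4-dimethoxy-2-(methoxymethoxy)benzene F5. HCl in MeOH at 40 °C then releases 4.

**Further compounds**
F1 | step 3 | 1-(3,4,5-trimethoxyphenyl)prop-2-en-1-one | COc1cc(C(=O)C=C)cc(OC)c1OC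
F2 | step 3 | (E)-3-(2-hydroxy-3,4-dimethoxyphenyl)-1-(3,4,5-trimethoxyphenyl)prop-2-en-1-one | COc1cc(C(=O)/C=C/c2ccc(OC)c(OC)c2O)cc(OC)c1OC
F3 | step 4 | (1R)-3-(2-hydroxy-3,4-dimethoxyphenyl)-1-(3,4,5-trimethoxyphenyl)propan-1-ol | COc1cc([C@H](O)CCc2ccc(OC)c(OC)c2O)cc(OC)c1OC
F4 | step 2 | 1,2-dimethoxy-3-(methoxymethoxy)benzene | COCOc1cccc(OC)c1OC
F5 | step 2 | 1-bromo-3,4-dimethoxy-2-(methoxymethoxy)benzene | COCOc1c(Br)ccc(OC)c1OC
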